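**Retrosynthetic overview**

- Last disconnection: the three benzyl ethers of the fully assembled flavonol are removed by hydrogenolysis.
- Key disconnection: the C4a–C5 bond of ring A. The strategy rests on ring A, whose carbons C5 (OH), C6 (H), C7 (OMe) and C8 (OMe) lie in that order between C4a and C8a of the pyranone ring C. They are the four ring carbons C1, C2, C3 and C4 of a 3,4-dimethoxycyclobutenone bound through C4 to the pyranone, so ring A forms by 4π opening and 6π closure.
- The cyclobutenone comes from 1,2-addition of the 2-aryl-3-benzyloxy-4-pyranone, metalated at the CH next to the ring oxygen, to methyl semisquarate (made from dimethyl squarate), followed by O-methylation.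
- The pyranone comes from furan and the ring B aldehyde by Achmatowicz ring expansion, enone epoxidation and acid-induced aromatisation.
- Ring order: ring B (purchased arene), ring C (from furan), ring A last.

Key step: step 14

Remark on the chemistry: methyl semisquarate is assumed not to be purchasable and is made from dimethyl squarate. The dihydropyranone intermediates are carried as racemic diastereomer mixtures because all their stereocentres vanish when the pyranone is formed. The target has no stereocentre.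

**Route**

Step 1
Reactants: 1 methyl 3,5-dihydroxy-4-methoxybenzoate
Product: 2 methyl 3,5-bis(benzyloxy)-4-methoxybenzoate
Conditions: BnBr, K2CO3, DMF, 60 °C
Reagents that add atoms: benzyl bromide, BrCc1ccccc1
Why: Williamson ether synthesis; both phenols are alkylated under carbonate conditions and the ester is untouched.

Step 2
Reactants: 2 methyl 3,5-bis(benzyloxy)-4-methoxybenzoate
Product: 3 [3,5-bis(benzyloxy)-4-methoxyphenyl]methanol
Conditions: LiAlH4, THF, 0 °C; H2O, 15% aq. NaOH work-up
Reagents that add atoms: none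
Why: Hydride reduction of the ester to the primary alcohol; aryl benzyl and methyl ethers are inert to LiAlH4.

Step 3
Reactants: 3 [3,5-bis(benzyloxy)-4-methoxyphenyl]methanol
Product: 4 3,5-bis(benzyloxy)-4-methoxybenzaldehyde
Conditions: activated MnO2, CH2Cl2, rt
Reagents that add atoms: none
Why: Chemoselective oxidation of a benzylic alcohol by MnO2, which stops at the aldehyde.

Step 4
Reactants: 5 furan; 4 3,5-bis(benzyloxy)-4-methoxybenzaldehyde
Product: 7 [3,5-bis(benzyloxy)-4-methoxyphenyl](furan-2-yl)methanol (racemic), via 2-furyllithium 6 (not isolated)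
Conditions: 5, n-BuLi, THF, 0 °C; then 4, −78 °C to rt; H2O
Reagents that add atoms: none
Why: α-Lithiation of furan followed by 1,2-addition of the organolithium to the aldehyde; the carbinol centre forms without control, which is acceptable because it becomes sp2 in step 8.

Step 5
Reactants: 7 [3,5-bis(benzyloxy)-4-methoxyphenyl](furan-2-yl)methanol
Product: 8 2-[3,5-bis(benzyloxy)-4-methoxyphenyl]-6-hydroxy-2H-pyran-3(6H)-one (racemic, mixture of C6 epimers)
Conditions: mCPBA, CH2Cl2, 0 °C
Reagents that add atoms: 3-chloroperbenzoic acid, OOC(=O)c1cccc(Cl)c1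
Why: Achmatowicz rearrangement: the furan, far more electron-rich than the trialkoxyarene, is oxidised to the ene-dione, which the carbinol oxygen closes to the pyranone hemiacetal; the anomeric centre forms as a mixture and is erased later.

Step 6
Reactants: 8 2-[3,5-bis(benzyloxy)-4-methoxyphenyl]-6-hydroxy-2H-pyran-3(6H)-one
Product: 9 2-[3,5-bis(benzyloxy)-4-methoxyphenyl]-6-methoxy-2H-pyran-3(6H)-one (racemic, mixture of C6 epimers)
Conditions: HC(OMe)3, BF3·OEt2 (cat.), CH2Cl2, 0 °C
Reagents that add atoms: trimethyl orthoformate, COC(OC)OC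
Why: Lewis-acid-mediated acetal exchange through the cyclic oxocarbenium ion; it locks the hemiacetal so that the base of step 7 cannot open the ring.

Step 7
Reactants: 9 2-[3,5-bis(benzyloxy)-4-methoxyphenyl]-6-methoxy-2H-pyran-3(6H)-one
Product: 10 4-[3,5-bis(benzyloxy)-4-methoxyphenyl]-2-methoxy-3,7-dioxabicyclo[4.1.0]heptan-5-one (racemic diastereomer mixture)
Conditions: 30% aq. H2O2, NaOH (cat.), MeOH, 0 °C
Reagents that add atoms: hydrogen peroxide, OO
Why: Weitz–Scheffer nucleophilic epoxidation of the enone; attack anti to the 6-methoxy group is expected, but the new stereocentres do not matter because step 8 erases them.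

Step 8
Reactants: 10 4-[3,5-bis(benzyloxy)-4-methoxyphenyl]-2-methoxy-3,7-dioxabicyclo[4.1.0]heptan-5-one
Product: 11 2-[3,5-bis(benzyloxy)-4-methoxyphenyl]-3-hydroxy-4H-pyran-4-one
Conditions: 1 M H2SO4, 1,4-dioxane, 80 °C
Reagents that add atoms: none
Why: Acid-catalysed isomerisation of the α,β-epoxy ketone to the diosphenol with β-elimination of methanol (the pathway of the classical maltol synthesis from 6-alkoxypyranone epoxides), driven by formation of the 3-hydroxy-4-pyranone; all sp3 stereocentres vanish.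

Step 9
Reactants: 11 2-[3,5-bis(benzyloxy)-4-methoxyphenyl]-3-hydroxy-4H-pyran-4-one
Product: 12 3-(benzyloxy)-2-[3,5-bis(benzyloxy)-4-methoxyphenyl]-4H-pyran-4-one
Conditions: BnBr, K2CO3, DMF, rt
Reagents that add atoms: benzyl bromide, BrCc1ccccc1
Why: Williamson benzylation of the acidic enolic 3-hydroxyl, as for maltol-type pyranones.

Step 10
Reactants: 13 dimethyl squarate (3,4-dimethoxycyclobut-3-ene-1,2-dione)
Product: 14 4-hydroxy-2,3-dimethoxycyclobut-2-en-1-one (racemic)
Conditions: LiAlH(OtBu)3, THF, −78 to −20 °C; cold 1 M HCl work-up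
Reagents that add atoms: none
Why: 1,2-Reduction of one of the two equivalent carbonyls by a mild, bulky hydride; the vinylogous ester that results is too electron-rich to be reduced again, and the racemic carbinol centre is lost in step 11.

Step 11
Reactants: 14 4-hydroxy-2,3-dimethoxycyclobut-2-en-1-one
Product: 15 3-methoxycyclobut-3-ene-1,2-dione (methyl semisquarate)
Conditions: conc. HCl (cat.), CH2Cl2, rt
Reagents that add atoms: water, O
Why: Acid-catalysed allylic transposition: ionisation of the carbinol gives an oxygen-stabilised cyclobutenyl cation that takes up water at the neighbouring methoxy-bearing carbon and expels methanol, the standard conversion of squarate 1,2-adducts into 3-alkoxycyclobutenediones.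

Step 12
Reactants: 12 3-(benzyloxy)-2-[3,5-bis(benzyloxy)-4-methoxyphenyl]-4H-pyran-4-one; 15 3-methoxycyclobut-3-ene-1,2-dione
Product: 17 4-{5-(benzyloxy)-6-[3,5-bis(benzyloxy)-4-methoxyphenyl]-4-oxo-4H-pyran-2-yl}-4-hydroxy-3-methoxycyclobut-2-en-1-one (racemic), via lithiated pyranone 16 (not isolated)
Conditions: LiTMP (from 2,2,6,6-tetramethylpiperidine and n-BuLi), THF, −78 °C, short metalation; cannulate into 15 (excess), THF, −78 °C; aq. NH4Cl, −78 °C
Reagents that add atoms: none
Why: Kinetic deprotonation by the hindered, non-nucleophilic amide at the most acidic ring CH (next to the ring oxygen, as in the C2 lithiation of chromones), then 1,2-addition of the organolithium to the ketone carbonyl of 15 that is not part of the vinylogous ester; the quaternary carbinol is racemic and needs no control.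

Step 13
Reactants: 17 4-{5-(benzyloxy)-6-[3,5-bis(benzyloxy)-4-methoxyphenyl]-4-oxo-4H-pyran-2-yl}-4-hydroxy-3-methoxycyclobut-2-en-1-one
Product: 18 4-{5-(benzyloxy)-6-[3,5-bis(benzyloxy)-4-methoxyphenyl]-4-oxo-4H-pyran-2-yl}-3,4-dimethoxycyclobut-2-en-1-one (racemic)
Conditions: MeI (excess), Ag2O, 4 Å MS, MeCN, rt, dark
Reagents that add atoms: iodomethane, CI
Why: Purdie-type O-methylation under near-neutral conditions, which avoids a free alkoxide that could open or rearrange the four-membered ring.

Step 14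
Reactants: 18 4-{5-(benzyloxy)-6-[3,5-bis(benzyloxy)-4-methoxyphenyl]-4-oxo-4H-pyran-2-yl}-3,4-dimethoxycyclobut-2-en-1-one
Product: 21 3-(benzyloxy)-2-[3,5-bis(benzyloxy)-4-methoxyphenyl]-5-hydroxy-7,8-dimethoxy-4H-chromen-4-one, via dienylketene 19 (not isolated), via cyclohexadienone 20 (not isolated)
Conditions: p-xylene (0.01 M, degassed), 138 °C, N2
Reagents that add atoms: none
Why: Heating opens the cyclobutenone by conrotatory 4π cleavage of the C1–C4 bond to dienylketene 19, whose ketene carbon then bonds to the only free pyranone carbon next to the point of attachment (the future C4a) in a thermal disrotatory 6π electrocyclisation to dienone 20, and enolisation to phenol 21 is driven by aromatisation of ring A and the hydrogen bond to C4=O. The closest known reaction type is the Moore-type thermal ring expansion of 4-aryl-, 4-heteroaryl- and 4-alkenyl-4-alkoxycyclobutenones to phenols. Ring A is closed as a six-membered carbocycle by this 6π closure across the pyranone C=C bond, with the ketene carbon becoming C5 (OH), the ring CH becoming C6 and the two methoxy carbons becoming C7 and C8. No stereocentre is created that persists: the quaternary carbon of 18 becomes sp2 C8 and the sp3 C4a of 20 is lost on tautomerisation. The step needs torquoselectivity, secured by the donor methoxy group on the sp3 carbon rotating outward so that the pyranonyl group turns inward toward the ketene (the opening is reversible, so any wrongly opened ketene returns to 18), and regioselectivity, fixed because the attachment carbon has the ring oxygen on its other side and only one neighbouring CH. High dilution in a dry, non-nucleophilic solvent keeps the ketene from dimerising or being trapped, and the enol-ether-like character of that pyranone CH matches the electrophilic ketene carbon.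

Step 15
Reactants: 21 3-(benzyloxy)-2-[3,5-bis(benzyloxy)-4-methoxyphenyl]-5-hydroxy-7,8-dimethoxy-4H-chromen-4-one
Product: 22 3,5-dihydroxy-2-(3,5-dihydroxy-4-methoxyphenyl)-7,8-dimethoxy-4H-chromen-4-one
Conditions: H2 (1 atm), 10% Pd/C, EtOAc/MeOH, rt
Reagents that add atoms: none
Why: Catalytic hydrogenolysis of the two aryl benzyl ethers and the enol benzyl ether; the tetrasubstituted, conjugated C2=C3 bond of the chromone and the methyl ethers should survive.

**Compound list**

1 | methyl 3,5-dihydroxy-4-methoxybenzoate | COC(=O)c1cc(O)c(OC)c(O)c1 | starting material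
2 | methyl 3,5-bis(benzyloxy)-4-methoxybenzoate | COC(=O)c1cc(OCc2ccccc2)c(OC)c(OCc2ccccc2)c1 | intermediate
3 | [3,5-bis(benzyloxy)-4-methoxyphenyl]methanol | OCc1cc(OCc2ccccc2)c(OC)c(OCc2ccccc2)c1 | intermediate
4 | 3,5-bis(benzyloxy)-4-methoxybenzaldehyde | O=Cc1cc(OCc2ccccc2)c(OC)c(OCc2ccccc2)c1 | intermediate
5 | furan | c1ccoc1 | starting material
6 | 2-furyllithium | [Li]c1ccco1 | intermediate
7 | [3,5-bis(benzyloxy)-4-methoxyphenyl](furan-2-yl)methanol (racemic) | OC(c1ccco1)c1cc(OCc2ccccc2)c(OC)c(OCc2ccccc2)c1 | intermediate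
8 | 2-[3,5-bis(benzyloxy)-4-methoxyphenyl]-6-hydroxy-2H-pyran-3(6H)-one (racemic, C6 epimers) | O=C1C=CC(O)OC1c1cc(OCc2ccccc2)c(OC)c(OCc2ccccc2)c1 | intermediate
9 | 2-[3,5-bis(benzyloxy)-4-methoxyphenyl]-6-methoxy-2H-pyran-3(6H)-one (racemic, C6 epimers) | COC1C=CC(=O)C(c2cc(OCc3ccccc3)c(OC)c(OCc3ccccc3)c2)O1 | intermediate
10 | 4-[3,5-bis(benzyloxy)-4-methoxyphenyl]-2-methoxy-3,7-dioxabicyclo[4.1.0]heptan-5-one (racemic diastereomer mixture) | COC1OC(c2cc(OCc3ccccc3)c(OC)c(OCc3ccccc3)c2)C(=O)C2OC12 | intermediate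
11 | 2-[3,5-bis(benzyloxy)-4-methoxyphenyl]-3-hydroxy-4H-pyran-4-one | O=c1ccoc(-c2cc(OCc3ccccc3)c(OC)c(OCc3ccccc3)c2)c1O | intermediate
12 | 3-(benzyloxy)-2-[3,5-bis(benzyloxy)-4-methoxyphenyl]-4H-pyran-4-one | O=c1ccoc(-c2cc(OCc3ccccc3)c(OC)c(OCc3ccccc3)c2)c1OCc1ccccc1 | intermediate
13 | dimethyl squarate | COC1=C(OC)C(=O)C1=O | starting material
14 | 4-hydroxy-2,3-dimethoxycyclobut-2-en-1-one (racemic) | COC1=C(OC)C(O)C1=O | intermediate
15 | 3-methoxycyclobut-3-ene-1,2-dione (methyl semisquarate) | COC1=CC(=O)C1=O | intermediate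
16 | {5-(benzyloxy)-6-[3,5-bis(benzyloxy)-4-methoxyphenyl]-4-oxo-4H-pyran-2-yl}lithium | [Li]c1cc(=O)c(OCc2ccccc2)c(-c2cc(OCc3ccccc3)c(OC)c(OCc3ccccc3)c2)o1 | intermediate
17 | 4-{5-(benzyloxy)-6-[3,5-bis(benzyloxy)-4-methoxyphenyl]-4-oxo-4H-pyran-2-yl}-4-hydroxy-3-methoxycyclobut-2-en-1-one (racemic) | COC1=CC(=O)C1(O)c1cc(=O)c(OCc2ccccc2)c(-c2cc(OCc3ccccc3)c(OC)c(OCc3ccccc3)c2)o1 | intermediate
18 | 4-{5-(benzyloxy)-6-[3,5-bis(benzyloxy)-4-methoxyphenyl]-4-oxo-4H-pyran-2-yl}-3,4-dimethoxycyclobut-2-en-1-one (racemic) | COC1=CC(=O)C1(OC)c1cc(=O)c(OCc2ccccc2)c(-c2cc(OCc3ccccc3)c(OC)c(OCc3ccccc3)c2)o1 | intermediate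
19 | (3Z)-4-{5-(benzyloxy)-6-[3,5-bis(benzyloxy)-4-methoxyphenyl]-4-oxo-4H-pyran-2-yl}-3,4-dimethoxybuta-1,3-dien-1-one | O=C=C/C(OC)=C(OC)\c1cc(=O)c(OCc2ccccc2)c(-c2cc(OCc3ccccc3)c(OC)c(OCc3ccccc3)c2)o1 | intermediate
20 | 3-(benzyloxy)-2-[3,5-bis(benzyloxy)-4-methoxyphenyl]-7,8-dimethoxy-4aH-chromene-4,5-dione (racemic) | COC1=CC(=O)C2C(=O)C(OCc3ccccc3)=C(c3cc(OCc4ccccc4)c(OC)c(OCc4ccccc4)c3)OC2=C1OC | intermediate
21 | 3-(benzyloxy)-2-[3,5-bis(benzyloxy)-4-methoxyphenyl]-5-hydroxy-7,8-dimethoxy-4H-chromen-4-one | COc1cc(O)c2c(=O)c(OCc3ccccc3)c(-c3cc(OCc4ccccc4)c(OC)c(OCc4ccccc4)c3)oc2c1OC | intermediate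
22 | 3,5-dihydroxy-2-(3,5-dihydroxy-4-methoxyphenyl)-7,8-dimethoxy-4H-chromen-4-one | COc1cc(O)c2c(=O)c(O)c(-c3cc(O)c(OC)c(O)c3)oc2c1OC | target

**Step count**

Total steps: 15. Longest linear sequence: 13 (steps 1 to 9 and 12 to 15, from compound 1); the squarate branch (steps 10 and 11) joins at step 12.

**Steps most likely to fail**

1. Step 14 (ring expansion). The dienylketene may dimerise or be intercepted before it closes onto the partly aromatic, electron-poor pyranone C=C bond, or inward rotation of the bulky pyranonyl group may be too unfavourable for productive opening. The fallback builds ring C last on a preformed ring A; it sets out from compound 4 and comes back at compound 22.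
 - Aldehyde 4 would be condensed under Claisen–Schmidt conditions (KOH, EtOH) with purchased 1-(2-hydroxy-3,4,6-trimethoxyphenyl)ethanone F1 to give (2E)-3-[3,5-bis(benzyloxy)-4-methoxyphenyl]-1-(2-hydroxy-3,4,6-trimethoxyphenyl)prop-2-en-1-one F2.
 - Oxidative cyclisation (I2 cat., DMSO, 120 °C) would give 2-[3,5-bis(benzyloxy)-4-methoxyphenyl]-5,7,8-trimethoxy-4H-chromen-4-one F3.
 - Epoxidation of the C2=C3 bond with dimethyldioxirane and acid-catalysed opening would give 2-[3,5-bis(benzyloxy)-4-methoxyphenyl]-3-hydroxy-5,7,8-trimethoxy-4H-chromen-4-one F4.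
 - AlCl3 in MeCN would cleave the peri 5-methyl ether selectively through chelation with C4=O to give 2-[3,5-bis(benzyloxy)-4-methoxyphenyl]-3,5-dihydroxy-7,8-dimethoxy-4H-chromen-4-one F5.
 - Hydrogenolysis (H2, Pd/C) would then give 22.

2. Step 12 (metalation and addition). Deprotonation may occur at the carbon next to the carbonyl, which opens the ring by β-elimination, or the lithiated pyranone may add to unmetalated pyranone before it meets the dione. The fallback separates metalation from carbonyl addition through an isolable halide; it sets out from compound 12 and comes back at compound 17.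
 - 12 would be zincated with TMPZnCl·LiCl (THF, rt), a base that tolerates the carbonyl group, to give chloro{5-(benzyloxy)-6-[3,5-bis(benzyloxy)-4-methoxyphenyl]-4-oxo-4H-pyran-2-yl}zinc F6.
 - Iodolysis (I2) would give 3-(benzyloxy)-2-[3,5-bis(benzyloxy)-4-methoxyphenyl]-6-iodo-4H-pyran-4-one F7, which is purified.
 - Iodine–magnesium exchange with iPrMgCl·LiCl at −78 °C would give chloro{5-(benzyloxy)-6-[3,5-bis(benzyloxy)-4-methoxyphenyl]-4-oxo-4H-pyran-2-yl}magnesium F8, which adds to 15 at −78 °C to give 17 after NH4Cl quench.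

3. Step 13 (O-methylation). Methylation may take place at the pyranone carbonyl oxygen (pyrylium salt formation) in preference to the hindered tertiary hydroxyl, or the hydroxycyclobutenone may rearrange on the basic silver oxide surface before it is alkylated. The fallback moves the methylation behind the ring expansion; it sets out from compound 17 and comes back at compound 21.
 - The free alcohol 17 would be heated directly (p-xylene, 138 °C, N2). The hydroxyl rotates outward as the methoxy group does, and the same opening and closure should give the hydroquinone 3-(benzyloxy)-2-[3,5-bis(benzyloxy)-4-methoxyphenyl]-5,8-dihydroxy-7-methoxy-4H-chromen-4-one F9, handled under N2 to prevent oxidation to the quinone.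
 - Selective methylation of the free 8-hydroxyl (MeI 1.1 equiv, K2CO3, acetone, rt), with the 5-hydroxyl held unreactive by its hydrogen bond to C4=O, would give 21.

**Further compounds**

F1 | step 14 | 1-(2-hydroxy-3,4,6-trimethoxyphenyl)ethanone (purchased building block) | CC(=O)c1c(O)c(OC)c(OC)cc1OC
F2 | step 14 | (2E)-3-[3,5-bis(benzyloxy)-4-methoxyphenyl]-1-(2-hydroxy-3,4,6-trimethoxyphenyl)prop-2-en-1-one | COc1cc(OC)c(C(=O)/C=C/c2cc(OCc3ccccc3)c(OC)c(OCc3ccccc3)c2)c(O)c1OC
F3 | step 14 | 2-[3,5-bis(benzyloxy)-4-methoxyphenyl]-5,7,8-trimethoxy-4H-chromen-4-one | COc1cc(OC)c2c(=O)cc(-c3cc(OCc4ccccc4)c(OC)c(OCc4ccccc4)c3)oc2c1OC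
F4 | step 14 | 2-[3,5-bis(benzyloxy)-4-methoxyphenyl]-3-hydroxy-5,7,8-trimethoxy-4H-chromen-4-one | COc1cc(OC)c2c(=O)c(O)c(-c3cc(OCc4ccccc4)c(OC)c(OCc4ccccc4)c3)oc2c1OC
F5 | step 14 | 2-[3,5-bis(benzyloxy)-4-methoxyphenyl]-3,5-dihydroxy-7,8-dimethoxy-4H-chromen-4-one | COc1cc(O)c2c(=O)c(O)c(-c3cc(OCc4ccccc4)c(OC)c(OCc4ccccc4)c3)oc2c1OC
F6 | step 12 | chloro{5-(benzyloxy)-6-[3,5-bis(benzyloxy)-4-methoxyphenyl]-4-oxo-4H-pyran-2-yl}zinc | Cl[Zn]c1cc(=O)c(OCc2ccccc2)c(-c2cc(OCc3ccccc3)c(OC)c(OCc3ccccc3)c2)o1
F7 | step 12 | 3-(benzyloxy)-2-[3,5-bis(benzyloxy)-4-methoxyphenyl]-6-iodo-4H-pyran-4-one | Ic1cc(=O)c(OCc2ccccc2)c(-c2cc(OCc3ccccc3)c(OC)c(OCc3ccccc3)c2)o1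
F8 | step 12 | chloro{5-(benzyloxy)-6-[3,5-bis(benzyloxy)-4-methoxyphenyl]-4-oxo-4H-pyran-2-yl}magnesium | Cl[Mg]c1cc(=O)c(OCc2ccccc2)c(-c2cc(OCc3ccccc3)c(OC)c(OCc3ccccc3)c2)o1
F9 | step 13 | 3-(benzyloxy)-2-[3,5-bis(benzyloxy)-4-methoxyphenyl]-5,8-dihydroxy-7-methoxy-4H-chromen-4-one | COc1cc(O)c2c(=O)c(OCc3ccccc3)c(-c3cc(OCc4ccccc4)c(OC)c(OCc4ccccc4)c3)oc2c1O
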